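Late in the delta run the curve had nearly gone flat: between 12.0 min and 20.0 min the reacted electrophile rose from 55.4% to 59.6% of the charge, though 40.4% still stood unreacted.

| setting | delta | beta | red | green | amber |
|---|---|---|---|---|---|
| electrophile | 0.20 M (fed, over 12 min) | 0.20 M (fed, over 12 min) | 0.20 M (fed, over 12 min) | 0.20 M (fed, over 12 min) | 0.20 M (fed, over 12 min) |
| nucleophile | 1.4 equiv | 2.6 equiv | 1.00 equiv | 1.30 equiv | 1.70 equiv |
| remark | run made earlier; the fed solution adds 0.20 times the starting volume | run made earlier; the fed solution adds 0.20 times the starting volume | the fed solution adds 0.20 times the starting volume | the fed solution adds 0.20 times the starting volume | the fed solution adds 0.20 times the starting volume |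
| time |  |  | 25 min | 25 min | 25 min |

| run | time / min | electrophile / % | target / % |
|---|---|---|---|
| delta | 2.00 | 9.5 | 5.7 |
| delta | 6.00 | 18.2 | 21.5 |
| delta | 12.0 | 44.6 | 35.7 |
| delta | 20.0 | 40.4 | 38.4 |
| beta | 2.00 | 7.1 | 7.6 |
| beta | 6.00 | 9.4 | 19.3 |
| beta | 12.0 | 22.1 | 33.8 |
| beta | 20.0 | 7.4 | 33.3 |

(scatter of a reading: 0.5 percentage points)

- amounts are per litre of the starting volume; all of the dose is in the solution fed
- steps that have been proposed: nucleophile + target -> over-reaction product; nucleophile + acid set free <-> protonated nucleophile; electrophile + nucleophile <-> acid set free + target
- percentages count the whole charge, also what has not yet gone in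

- part of the electrophile that has reacted at the end, red
- part of the electrophile that has reacted at the end, green
- part of the electrophile that has reacted at the end, amber
- what raising the equivalents of nucleophile from its lowest to its highest value here does to the part of the electrophile that has reacted (changes below 5 percentage points count as none) (it falls / no change / it rises)

I read that level as a nucleophile balance. Each electrophile reacted takes one nucleophile, the acid set free takes a second, and each over-reaction takes one more. In delta, 21.2% of the charge had gone on past target. So the price p came to 2.36, where p is the nucleophile used per electrophile reacted. Multiplied by the reacted share, p gave 1.41 equivalents, which matched the 1.4 equiv charged. Beta at 20.0 min had a price of 2.64, and it had used 2.44 of its 2.6 equiv.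

The level L is therefore the equivalents divided by p. I used delta's price, because its charge lies inside the asked range. That gave L of 42.5% for red, 55.2% for green and 72.2% for amber, a rise of 30 percentage points.

Now the curve for red. Reacted electrophile cannot outrun the steady feed, so its starting slope is at most 0.0167 M min⁻¹. That line meets L at 5.09 min, which I took as a first estimate of the knee in red. In delta the reacted curve lagged its feed, so I expected a rounder and later knee. Past the knee I drew electrophile in red piling up, crossing the reacted line near 10.2 min, and reaching about 57.5% when the feed ends.

The forecast gave 43.5%, 55.5% and 69.5%, and its verdict was it rises. Its ground was the same balance: “Each electrophile reacted uses two nucleophile”. It differed from mine by letting the price grow, so its amber figure is lower than my 72.2%.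

    nucleophile + target → over-reaction product (k = 0.0152 L mol⁻¹ s⁻¹)
    nucleophile + acid set free ⇌ protonated nucleophile, settled at all times (K = 27000 L mol⁻¹)
    electrophile + nucleophile ⇌ acid set free + target (K = 1.47, k = 0.0419 L mol⁻¹ s⁻¹)

The flasks gave 44.8%, 56.2% and 70.2%: it rises, by 25 points. The forecast stood within its margins. At 25 min red held 0.62% of its nucleophile against 55% of its electrophile, so nucleophile was the limiting reagent. The next flask was red with 2.50 equiv of nucleophile. Beta's price was the nearer one, and it gave L of 94.7%. That flask reached 92.3%, with 3.04% of its nucleophile left. In that flask target stood at 34.3% of the electrophile charged, and over-reaction product held the most of it, 58.0%.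

The earlier runs and the new flask come from a simulation with made-up constants, and the scatter is random.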